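The readings are calculated for substances that don't exist; scatter was added.

in all of them: free monomer 0.80 M
- north-west: initiator 1.7 mM; the very flask that is asked about, followed so far
- north: initiator 1.1 mM; run made earlier
- flask: initiator 1.7 mM; time 2.5 d

north-west run (percent of the free monomer charged)

| time / h | monomer in chains / % | free monomer / % |
|---|---|---|
| 2.00 | 14.2 | 85.0 |
| 4.00 | 34.5 | 62.8 |
| 10.0 | 60.2 | 29.3 |
| 25.0 | 66.5 | 15.9 |

north run (percent of the free monomer charged)

| time / d | monomer in chains / % | free monomer / % |
|---|---|---|
| 0.625 | 60.6 | 32.3 |
| 1.25 | 67.0 | 22.6 |
| 2.08 | 69.0 | 18.6 |
| 2.50 | 69.6 | 17.5 |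

(standard deviation of a reading: 0.5 percentage points)



* amount of monomer in chains in the flask at 2.5 d, in percent of the free monomer charged
* amount of free monomer in the flask at 2.5 d, in percent of the free monomer charged
* amount of isomer of the product in the flask at 2.5 d, in percent of the free monomer charged

I began with a balance: I counted what was neither free monomer nor monomer in chains as isomer of the product. The north flask, with 1.1 mM of initiator, held 12.9% of isomer at 2.50 d. The north-west flask, with 1.7 mM, held more, 17.6%, at 25.0 h. Yet both were charged with 0.80 M of free monomer, and in the north flask its loss was dying away.

That loss ran at 0.0482 d⁻¹ of the charge around 20.6% left, then at 0.0262 d⁻¹ around 18.1%. A straight line through these two points reaches zero loss at 15.0%. I call the matching concentration, 0.120 M, the floor: the c(free monomer) at which free monomer stops falling, the equilibrium monomer concentration. It is a rough reading, since both slopes rest on small differences with a scatter of 0.5 percentage points. I assumed that the floor does not move with initiator, so I expected both flasks to end near it and to part in how the rest divides between chains and isomer. For the north-west flask at 2.5 d, I committed to about 15.0% free monomer.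

The forecast gave 67.6% in chains, 12.5% free monomer and 19.9% isomer, below my floor for free monomer: “Extrapolating the flask run from 25 h to 60 h with that tail, free monomer falls from 15.9 to about 12.5%.”

The flask gave 63.7%, 14.9% and 21.0%, and the forecast stands within tolerance on each.

    living end + free monomer → dead end (k = 0.340 M⁻¹ h⁻¹)
    monomer in chains → over-reaction product (k = 7.36 × 10⁻⁵ h⁻¹)
    free monomer + initiator → living end + monomer in chains (k = 0.314 M⁻¹ h⁻¹)
    free monomer + living end → monomer in chains + living end, rate k4*[living end]*[free monomer] (k = 338 M⁻¹ h⁻¹)
    monomer in chains + initiator ⇌ isomer of the product + initiator, rate k5*[initiator]*[monomer in chains] forward; the back reaction follows from the equilibrium constant (K = 0.397, k = 64.9 M⁻¹ h⁻¹)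
    monomer in chains + living end → free monomer + living end, rate k6*[living end] as long as [monomer in chains] is above zero (k = 40.1 h⁻¹)

The flask's free monomer was 0.119 M, beside the floor of 0.120 M, and it was still 14.8% of the charge at 25.0 d. A further flask was charged with 0.20 M of free monomer, all else as in the recipe. There the same floor is 60.0% of the charge, and that flask held 59.2% free monomer at 2.50 d.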